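(The earlier runs and the new flask were generated by integration with made-up constants, noise included.)

| setting | violet | flask |
|---|---|---|
| starting material | 0.10 M | 0.10 M |
| coupling partner | 0.50 M | 0.500 M |
| remark | the very flask that is asked about, followed so far |  |
| time |  | 1.0 h |

**Partner in excess.** In this flask the coupling partner is charged at 0.500 M, more than the 0.10 M of starting material, so [coupling partner] falls little, and I reckon with a rate proportional to [starting material][coupling partner].

violet run (percent of the starting material charged)

| time / min | target / % | side product / % |
|---|---|---|
| 2.50 | 3.2 | 1.2 |
| 8.00 | 9.7 | 1.4 |
| 15.0 | 16.6 | 1.1 |
| 20.0 | 23.0 | 0.8 |
| 30.0 | 32.2 | 0.6 |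

(standard deviation of a reading: 1 percentage point)

- how much target there is at 1.0 h, in percent of the starting material charged
- how much side product there is at 1.0 h, in percent of the starting material charged
- amount of target if the flask were left three thousand times as long, in percent of the starting material charged

**One constant.** Minus the natural logarithm of the fraction not turned into target, divided by time and by [coupling partner], gives 0.0259 L mol⁻¹ min⁻¹ at the last reading. This is my partner constant, a reading that carries the scatter of 1 percentage point.

**The bracket.** Held at its charge for 1.0 h, [coupling partner] is too high, so 54.0% target is a bound from above. That much target leaves 0.446 M, too low for the whole run, so 50.0% is a bound from below. The mean of the two concentrations, 0.473 M, gives 52.1%. Put back for a second round, that answer gives 52.1%, and I commit to it.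

**Side product.** Its readings run between 0.6% and 1.4%, a spread smaller than the scatter, so I cannot tell rise from fall and bracket the target alone.

**The forecast.** The forecast gives 53% target, inside my bracket and above my 52.1%, with 0.2% side product and 97% in the long run, holding that "the reaction is pseudo-first-order in starting material".

**The result.** This flask gives 52.9% target, inside the bracket, 3.73% side product and 93.7% in the long run.

    starting material + coupling partner → target (k = 0.0280 L mol⁻¹ min⁻¹)
    starting material + 2 coupling partner → side product (k = 0.00420 L² mol⁻² min⁻¹)

**Rates compared.** In this flask the target step uses starting material 13 times as fast as the side step at the start and 15 times as fast at 1.00 h, and target stands 14.2 times above side product then. For the neighbour flask with 0.30 M of coupling partner, one round of the same reckoning gives 35.4%, and that flask holds 37.0% target.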